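**Plan**

Labdane numbering is used: ring A = C-1 to C-5 and C-10, ring B = C-5 to C-10, C-17 = exocyclic CH2 on C-8, C-18 = CH2OAc on C-4.
Retrosynthesis: adjust the C-15 and C-18 oxygen functions, put an oxygen back on C-6, then cut ring B at C-6–C-7 and at C-9–C-10 together, which leads to a bis-allylic ether with the bridge C-6–O–C-9. This ether is cut into a ring A allylic bromide and a chain allylic alcohol.
Enabling feature: C-7, C-8, C-17 and C-9 of ring B are the isobutenyl end of a citronellyl chain, and C-10=C-5–C-6 is an allyl unit of ring A. Joined through oxygen, they allow a [2,3] shift, a [3,3] shift and an ene closure to build ring B as a formal [3+3] annulation.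
Forward order: ring A first (Birch dearomatisation of 3-methoxybenzyl alcohol, catalytic asymmetric methyl addition, transposed allylic bromide). The chain comes from (S)-citronellol, which supplies C-7 to C-9 and C-11 to C-17 intact. Williamson union, ring B in step 11, then C-6 deoxygenation, MOM to acetate, silyl ether to acid.
Stereochemistry: C-13 from (S)-citronellol; C-4 from the chiral copper catalyst; the C-9–O centre (Shi epoxidation) is relayed to C-6 by the [2,3] shift and from there to C-10 and C-9 by the chair [3,3] shift; C-5 from enolate protonation; the C-6 carbinol is deleted.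

Key step: step 11

**Route**

Step 1
Reactants: 1 3-methoxybenzyl alcohol
Product: 3 3-(hydroxymethyl)cyclohex-2-en-1-one, via Birch diene 2 (not isolated)
Conditions: Li, NH3 (l), THF, t-BuOH, −78 °C; then 2 M HCl, THF, 20 °C
Reagents that add atoms: water, O
Why: Birch reduction of the anisole ring (the benzylic oxygen is carried as its lithium alkoxide and is not cleaved) gives the 1-methoxy-1,4-diene, whose enol ether is hydrolysed and conjugated by acid, a dearomatisation that delivers the six carbons of ring A and C-18.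

Step 2
Reactants: 3 3-(hydroxymethyl)cyclohex-2-en-1-one
Product: 4 3-[(methoxymethoxy)methyl]cyclohex-2-en-1-one
Conditions: MOMCl, i-Pr2NEt, CH2Cl2, 0 to 20 °C
Reagents that add atoms: chloromethyl methyl ether, COCCl
Why: O-alkylation of the primary alcohol gives a MOM ether, a small protecting group without acidic C–H that should survive the organometallic, strongly basic and Lewis acidic steps ahead.

Step 3
Reactants: 4 3-[(methoxymethoxy)methyl]cyclohex-2-en-1-one
Product: 6 {[(3R)-3-[(methoxymethoxy)methyl]-3-methylcyclohex-1-en-1-yl]oxy}trimethylsilane, via aluminium enolate 5 (not isolated)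
Conditions: Me3Al, Cu(O2C-C4H3S) (copper thiophene-2-carboxylate, 5 mol %), binaphthol-derived N,N-bis(1-phenylethyl)phosphoramidite (10 mol %, enantiomer chosen for the R product), Et2O, −30 °C; then TMSOTf, THF, −30 to 0 °C
Reagents that add atoms: trimethylaluminium, C[Al](C)C; trimethylsilyl trifluoromethanesulfonate, C[Si](C)(C)OS(=O)(=O)C(F)(F)F
Why: Copper-catalysed asymmetric conjugate addition of Me3Al to a 3-substituted cyclohexenone sets the quaternary C-4 (R) by catalyst control of the enone face, and O-silylation of the aluminium enolate fixes the enolate toward C-5.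

Step 4
Reactants: 6 {[(3R)-3-[(methoxymethoxy)methyl]-3-methylcyclohex-1-en-1-yl]oxy}trimethylsilane
Product: 9 (3R)-3-[(methoxymethoxy)methyl]-3-methyl-2-methylidenecyclohexan-1-one, via Mannich base 7 (not isolated), via ammonium iodide 8 (not isolated)
Conditions: Eschenmoser's salt (CH2=NMe2 iodide), CH2Cl2, 20 °C; MeI; then aq. NaHCO3
Reagents that add atoms: N,N-dimethylmethyleneiminium iodide, C=[N+](C)C.[I-]
Why: The regiodefined silyl enol ether undergoes a Mannich reaction only at C-5, and quaternisation followed by E1cB loss of trimethylamine gives the methylidene ketone, which brings in C-6.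

Step 5
Reactants: 9 (3R)-3-[(methoxymethoxy)methyl]-3-methyl-2-methylidenecyclohexan-1-one
Product: 10 (3R)-3-[(methoxymethoxy)methyl]-1,3-dimethyl-2-methylidenecyclohexan-1-ol (both C-1 epimers)
Conditions: MeLi, Et2O, −78 °C; then H2O
Reagents that add atoms: methyllithium, [Li]C
Why: 1,2-Addition of the hard organolithium to the ketone installs the C-10 methyl (C-20); the new carbinol centre need not be controlled because it becomes sp2 in step 6.

Step 6
Reactants: 10 (3R)-3-[(methoxymethoxy)methyl]-1,3-dimethyl-2-methylidenecyclohexan-1-ol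
Product: 11 (6R)-1-(bromomethyl)-6-[(methoxymethoxy)methyl]-2,6-dimethylcyclohex-1-ene
Conditions: PBr3, pyridine, Et2O, −30 to 0 °C
Reagents that add atoms: phosphorus tribromide, BrP(Br)Br
Why: Bromination with allylic transposition (SN2') puts bromide on the methylidene carbon and moves the alkene to the tetrasubstituted C-5=C-10 position, the thermodynamically favoured primary allylic bromide.

Step 7
Reactants: 12 (S)-citronellol [(3S)-3,7-dimethyloct-6-en-1-ol]
Product: 13 tert-butyl{[(3S)-3,7-dimethyloct-6-en-1-yl]oxy}diphenylsilane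
Conditions: TBDPSCl, imidazole, CH2Cl2, 20 °C
Reagents that add atoms: tert-butyl(chloro)diphenylsilane, CC(C)(C)[Si](Cl)(c1ccccc1)c1ccccc1
Why: Silylation protects the future C-15 oxygen as a robust ether while the C-13 stereocentre of the chiral pool is left untouched.

Step 8
Reactants: 13 tert-butyl{[(3S)-3,7-dimethyloct-6-en-1-yl]oxy}diphenylsilane
Product: 14 tert-butyl{[(3S)-5-[(2R)-3,3-dimethyloxiran-2-yl]-3-methylpentyl]oxy}diphenylsilane
Conditions: D-fructose-derived Shi ketone (30 mol %), Oxone (2KHSO5·KHSO4·K2SO4), K2CO3, Bu4NHSO4, MeCN/dimethoxymethane/aq. buffer pH 10.5, 0 °C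
Reagents that add atoms: potassium peroxymonosulfate, [K+].[O-]S(=O)(=O)OO
Why: Shi epoxidation of the trisubstituted alkene through the chiral dioxirane (spiro transition state) should give the (R)-epoxide under reagent control, the remote C-13 centre having no influence.

Step 9
Reactants: 14 tert-butyl{[(3S)-5-[(2R)-3,3-dimethyloxiran-2-yl]-3-methylpentyl]oxy}diphenylsilane
Product: 15 (3R,6S)-8-[(tert-butyldiphenylsilyl)oxy]-2,6-dimethyloct-1-en-3-ol
Conditions: Et2Al(NC9H18) (diethylaluminium 2,2,6,6-tetramethylpiperidide, from Et2AlCl and lithium 2,2,6,6-tetramethylpiperidide), toluene, 0 °C; then 1 M HCl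
Reagents that add atoms: none
Why: The aluminium amide isomerises the 2,2-dimethyl epoxide to the allylic alcohol by syn removal of a methyl hydrogen, giving the isopropenyl carbinol with the C–O stereocentre (future C-9) unchanged.

Step 10
Reactants: 15 (3R,6S)-8-[(tert-butyldiphenylsilyl)oxy]-2,6-dimethyloct-1-en-3-ol; 11 (6R)-1-(bromomethyl)-6-[(methoxymethoxy)methyl]-2,6-dimethylcyclohex-1-ene
Product: 16 tert-butyl{[(3S,6R)-6-{[(6R)-6-[(methoxymethoxy)methyl]-2,6-dimethylcyclohex-1-en-1-yl]methoxy}-3,7-dimethyloct-7-en-1-yl]oxy}diphenylsilane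
Conditions: NaH, Bu4NI (cat.), THF, 0 to 20 °C
Reagents that add atoms: none
Why: Williamson ether synthesis by SN2 attack of the secondary alkoxide on the primary allylic bromide (SN2' at the fully substituted C-10 is disfavoured) installs the C-6–O–C-9 tether without touching the carbinol stereocentre.

Step 11
Reactants: 16 tert-butyl{[(3S,6R)-6-{[(6R)-6-[(methoxymethoxy)methyl]-2,6-dimethylcyclohex-1-en-1-yl]methoxy}-3,7-dimethyloct-7-en-1-yl]oxy}diphenylsilane
Product: 20 (13S)-15-[(tert-butyldiphenylsilyl)oxy]-18-(methoxymethoxy)labd-8(17)-en-6β-ol, via potassium alkoxide 17 (not isolated), via potassium enolate 18 (not isolated), via aldehyde 19 (not isolated)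
Conditions: KH, 18-crown-6, THF, 0 to 40 °C; AcOH (to neutrality), −78 °C; solvent changed to CH2Cl2; Me2AlCl, −78 to 0 °C; 1 M HCl work-up
Reagents that add atoms: none
Why: Proposed new method: KH/18-crown-6 should metalate the ether at C-6, the allylic potassium species rearranges by a [2,3]-Wittig shift (C-6 to the methylidene carbon C-7, oxygen from C-9 to C-6) to the 1,5-dien-3-olate 17, and this undergoes the anion-accelerated oxy-Cope [3,3] shift, which cuts the temporary C-6–C-7 link and makes the quaternary C-9–C-10 bond, leaving enolate 18 with a new isopropenyl group on C-9; after protonation to 19, Me2AlCl induces an intramolecular carbonyl-ene reaction in which C-7 adds to the formyl carbon C-6 and a C-17 hydrogen passes to oxygen, so that ring B and its exocyclic methylene appear together. The closest known reaction types are the tandem [2,3]-Wittig/anionic oxy-Cope rearrangement of bis-allylic ethers to δ,ε-unsaturated aldehydes and the Lewis acid carbonyl-ene cyclisation of 5-methylhex-5-enals to 3-methylenecyclohexanols; running them in one flask as a [3+3] annulation onto a tetrasubstituted ring alkene is untested. Ring B closes in the ene event by a six-membered, 6-exo-trig attack of the alkene terminus on the aldehyde, through a chair in which the C-6 and C-9 bonds of ring A are both equatorial, which gives the trans ring fusion. Stereocentres: the C-6 carbinol of 17 is set by the C-9–O centre of 16 through the envelope transition state of the [2,3] shift (chain pseudo-equatorial, hence E alkene; cyclohexenyl group exo), and it is relayed to C-10 and C-9 through a chair [3,3] transition state with the oxido group equatorial (axial it would meet the C-10 methyl), the E alkene putting H-9 anti to that methyl; C-5 follows from protonation of 18 on the face away from the axial methyl groups on C-4 and C-10, and C-6 of 20 (oxygen axial in the ene transition state) is removed in step 13. The step needs metalation at the CH2 of C-6 and not at the hindered C-9 methine, E selectivity in the [2,3] shift despite the 2-methyl group of the migrating allyl unit, and ene instead of Prins-type closure, which the proton-scavenging Me2AlCl at low temperature favours.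

Step 12
Reactants: 20 (13S)-15-[(tert-butyldiphenylsilyl)oxy]-18-(methoxymethoxy)labd-8(17)-en-6β-ol
Product: 21 O-[(13S)-15-[(tert-butyldiphenylsilyl)oxy]-18-(methoxymethoxy)labd-8(17)-en-6β-yl] S-methyl carbonodithioate
Conditions: NaH, imidazole (cat.), THF, 20 °C; CS2; MeI
Reagents that add atoms: carbon disulfide, S=C=S; iodomethane, CI
Why: Xanthate formation: the alkoxide adds to the small linear electrophile CS2, which should reach even the axial hydroxyl, and S-methylation gives the radical precursor.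

Step 13
Reactants: 21 O-[(13S)-15-[(tert-butyldiphenylsilyl)oxy]-18-(methoxymethoxy)labd-8(17)-en-6β-yl] S-methyl carbonodithioate
Product: 22 (13S)-15-[(tert-butyldiphenylsilyl)oxy]-18-(methoxymethoxy)labd-8(17)-ene
Conditions: Bu3SnH (high concentration), AIBN (cat.), toluene, 110 °C
Reagents that add atoms: none
Why: Barton–McCombie deoxygenation: the stannyl radical adds to C=S, the C-6–O bond fragments and the secondary radical takes hydrogen from the stannane faster than its reversible 3-exo closure onto the exocyclic alkene can divert it.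

Step 14
Reactants: 22 (13S)-15-[(tert-butyldiphenylsilyl)oxy]-18-(methoxymethoxy)labd-8(17)-ene
Product: 23 (13S)-15-[(tert-butyldiphenylsilyl)oxy]labd-8(17)-en-18-ol
Conditions: ZnBr2, n-PrSH, CH2Cl2, 0 °C
Reagents that add atoms: none
Why: Lewis acid activation of the MOM acetal with capture of the oxocarbenium ion by the thiol frees the primary alcohol under conditions that leave the silyl ether and the exocyclic alkene alone.

Step 15
Reactants: 23 (13S)-15-[(tert-butyldiphenylsilyl)oxy]labd-8(17)-en-18-ol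
Product: 24 (13S)-15-[(tert-butyldiphenylsilyl)oxy]labd-8(17)-en-18-yl acetate
Conditions: Ac2O, pyridine, DMAP (cat.), CH2Cl2, 20 °C
Reagents that add atoms: acetic anhydride, CC(=O)OC(C)=O
Why: DMAP-catalysed acylation converts the neopentyl-type primary alcohol into the acetate of the target.

Step 16
Reactants: 24 (13S)-15-[(tert-butyldiphenylsilyl)oxy]labd-8(17)-en-18-yl acetate
Product: 25 (13S)-15-hydroxylabd-8(17)-en-18-yl acetate
Conditions: Bu4NF, AcOH, THF, 20 °C
Reagents that add atoms: none
Why: Fluoride cleaves the Si–O bond, and buffering with acetic acid keeps the acetate from being cleaved.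

Step 17
Reactants: 25 (13S)-15-hydroxylabd-8(17)-en-18-yl acetate
Product: 26 (13S)-18-acetoxylabd-8(17)-en-15-oic acid (target)
Conditions: TEMPO (cat.), PhI(OAc)2, MeCN/H2O, 20 °C
Reagents that add atoms: water, O
Why: Oxoammonium-mediated oxidation takes the primary alcohol through the aldehyde hydrate to the carboxylic acid without affecting the 1,1-disubstituted alkene or the acetate.

**Compound list**

1 | 3-methoxybenzyl alcohol | COc1cccc(CO)c1 | starting material
2 | (5-methoxycyclohexa-1,4-dien-1-yl)methanol | OCC1=CCC=C(OC)C1 | intermediate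
3 | 3-(hydroxymethyl)cyclohex-2-en-1-one | O=C1C=C(CO)CCC1 | intermediate
4 | 3-[(methoxymethoxy)methyl]cyclohex-2-en-1-one | O=C1C=C(COCOC)CCC1 | intermediate
5 | dimethyl({(3R)-3-[(methoxymethoxy)methyl]-3-methylcyclohex-1-en-1-yl}oxy)alumane | C[Al](C)OC1=C[C@](C)(COCOC)CCC1 | intermediate
6 | {[(3R)-3-[(methoxymethoxy)methyl]-3-methylcyclohex-1-en-1-yl]oxy}trimethylsilane | C[Si](C)(C)OC1=C[C@](C)(COCOC)CCC1 | intermediate
7 | (3R)-2-[(dimethylamino)methyl]-3-[(methoxymethoxy)methyl]-3-methylcyclohexan-1-one (C-2 epimers) | CN(C)CC1C(=O)CCC[C@@]1(C)COCOC | intermediate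
8 | {[(6R)-6-[(methoxymethoxy)methyl]-6-methyl-2-oxocyclohexyl]methyl}trimethylammonium iodide (C-1 epimers) | C[N+](C)(C)CC1C(=O)CCC[C@@]1(C)COCOC.[I-] | intermediate
9 | (3R)-3-[(methoxymethoxy)methyl]-3-methyl-2-methylidenecyclohexan-1-one | C=C1C(=O)CCC[C@@]1(C)COCOC | intermediate
10 | (3R)-3-[(methoxymethoxy)methyl]-1,3-dimethyl-2-methylidenecyclohexan-1-ol (C-1 epimers) | C=C1C(C)(O)CCC[C@@]1(C)COCOC | intermediate
11 | (6R)-1-(bromomethyl)-6-[(methoxymethoxy)methyl]-2,6-dimethylcyclohex-1-ene | BrCC1=C(C)CCC[C@@]1(C)COCOC | intermediate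
12 | (S)-citronellol, (3S)-3,7-dimethyloct-6-en-1-ol | C[C@H](CCO)CCC=C(C)C | starting material
13 | tert-butyl{[(3S)-3,7-dimethyloct-6-en-1-yl]oxy}diphenylsilane | C[C@H](CCO[Si](c1ccccc1)(c1ccccc1)C(C)(C)C)CCC=C(C)C | intermediate
14 | tert-butyl{[(3S)-5-[(2R)-3,3-dimethyloxiran-2-yl]-3-methylpentyl]oxy}diphenylsilane | C[C@H](CCO[Si](c1ccccc1)(c1ccccc1)C(C)(C)C)CC[C@H]1OC1(C)C | intermediate
15 | (3R,6S)-8-[(tert-butyldiphenylsilyl)oxy]-2,6-dimethyloct-1-en-3-ol | C[C@H](CCO[Si](c1ccccc1)(c1ccccc1)C(C)(C)C)CC[C@@H](O)C(C)=C | intermediate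
16 | tert-butyl{[(3S,6R)-6-{[(6R)-6-[(methoxymethoxy)methyl]-2,6-dimethylcyclohex-1-en-1-yl]methoxy}-3,7-dimethyloct-7-en-1-yl]oxy}diphenylsilane | C=C(C)[C@H](OCC1=C(C)CCC[C@@]1(C)COCOC)CC[C@H](C)CCO[Si](c2ccccc2)(c3ccccc3)C(C)(C)C | intermediate
17 | potassium (1S,3E,7S)-9-[(tert-butyldiphenylsilyl)oxy]-1-{(6R)-6-[(methoxymethoxy)methyl]-2,6-dimethylcyclohex-1-en-1-yl}-3,7-dimethylnon-3-en-1-olate | [K+].[O-][C@@H](C/C(C)=C/CC[C@H](C)CCO[Si](c2ccccc2)(c3ccccc3)C(C)(C)C)C1=C(C)CCC[C@@]1(C)COCOC | intermediate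
18 | potassium enolate of 19: potassium {(2R,6R)-2-[(3S,6S)-8-[(tert-butyldiphenylsilyl)oxy]-2,6-dimethyloct-1-en-3-yl]-6-[(methoxymethoxy)methyl]-2,6-dimethylcyclohexylidene}methanolate | [K+].[O-]C=C1[C@](C)(COCOC)CCC[C@]1(C)[C@H](C(C)=C)CC[C@H](C)CCO[Si](c2ccccc2)(c3ccccc3)C(C)(C)C | intermediate
19 | (1R,2R,6R)-2-[(3S,6S)-8-[(tert-butyldiphenylsilyl)oxy]-2,6-dimethyloct-1-en-3-yl]-6-[(methoxymethoxy)methyl]-2,6-dimethylcyclohexane-1-carbaldehyde | O=C[C@H]1[C@](C)(COCOC)CCC[C@]1(C)[C@H](C(C)=C)CC[C@H](C)CCO[Si](c2ccccc2)(c3ccccc3)C(C)(C)C | intermediate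
20 | (4R,5R,6R,9S,10R,13S)-15-[(tert-butyldiphenylsilyl)oxy]-18-(methoxymethoxy)labd-8(17)-en-6β-ol (trans-decalin, axial 6-OH) | C=C1C[C@@H](O)[C@H]2[C@](C)(COCOC)CCC[C@]2(C)[C@H]1CC[C@H](C)CCO[Si](c3ccccc3)(c4ccccc4)C(C)(C)C | intermediate
21 | O-[(13S)-15-[(tert-butyldiphenylsilyl)oxy]-18-(methoxymethoxy)labd-8(17)-en-6β-yl] S-methyl carbonodithioate | C=C1C[C@@H](OC(=S)SC)[C@H]2[C@](C)(COCOC)CCC[C@]2(C)[C@H]1CC[C@H](C)CCO[Si](c3ccccc3)(c4ccccc4)C(C)(C)C | intermediate
22 | (4R,5R,9S,10R,13S)-15-[(tert-butyldiphenylsilyl)oxy]-18-(methoxymethoxy)labd-8(17)-ene | C=C1CC[C@H]2[C@](C)(COCOC)CCC[C@]2(C)[C@H]1CC[C@H](C)CCO[Si](c3ccccc3)(c4ccccc4)C(C)(C)C | intermediate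
23 | (13S)-15-[(tert-butyldiphenylsilyl)oxy]labd-8(17)-en-18-ol | C=C1CC[C@H]2[C@](C)(CO)CCC[C@]2(C)[C@H]1CC[C@H](C)CCO[Si](c3ccccc3)(c4ccccc4)C(C)(C)C | intermediate
24 | (13S)-15-[(tert-butyldiphenylsilyl)oxy]labd-8(17)-en-18-yl acetate | C=C1CC[C@H]2[C@](C)(COC(C)=O)CCC[C@]2(C)[C@H]1CC[C@H](C)CCO[Si](c3ccccc3)(c4ccccc4)C(C)(C)C | intermediate
25 | (13S)-15-hydroxylabd-8(17)-en-18-yl acetate | C=C1CC[C@H]2[C@](C)(COC(C)=O)CCC[C@]2(C)[C@H]1CC[C@H](C)CCO | intermediate
26 | (13S)-18-acetoxylabd-8(17)-en-15-oic acid, (3S)-5-[(1S,4aR,5R,8aR)-5-(acetoxymethyl)-5,8a-dimethyl-2-methylidenedecahydronaphthalen-1-yl]-3-methylpentanoic acid | C=C1CC[C@H]2[C@](C)(COC(C)=O)CCC[C@]2(C)[C@H]1CC[C@H](C)CC(=O)O | target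

**Summary**

Total step count: 17. Longest linear sequence: 14 steps (steps 1–6, then 10–17); the chain branch (steps 7–9) joins at step 10.

Steps most likely to fail:

1. Step 11. Metalation may occur at the wrong allylic carbon, and the [2,3] shift may lose its E selectivity because of the 2-methyl group on the migrating allyl unit. Either would scramble the relay of configuration to C-10 and C-9. Fragmentation of the potassium alkoxide (retro-allylation) and Prins-type instead of ene closure are further failure modes. Fallback (known reactions; sets out from 11 and 13, comes back at 19): the dienol is assembled without the oxygen tether, with alkene geometry and carbinol configuration fixed separately. Oxidation of bromide 11 with N-methylmorpholine N-oxide should give (6R)-6-[(methoxymethoxy)methyl]-2,6-dimethylcyclohex-1-ene-1-carbaldehyde F1. Allylic oxidation of 13 (SeO2, t-BuOOH) should give (2E,6S)-8-[(tert-butyldiphenylsilyl)oxy]-2,6-dimethyloct-2-en-1-ol F2, which PPh3/CCl4 converts into tert-butyl{[(3S,6E)-8-chloro-3,7-dimethyloct-6-en-1-yl]oxy}diphenylsilane F3. The allylbarium reagent from F3 (activated barium from BaI2 and lithium biphenylide, THF, −78 °C) adds to F1 through its unsubstituted carbon with retention of the E geometry, giving (3E,7S)-9-[(tert-butyldiphenylsilyl)oxy]-1-{(6R)-6-[(methoxymethoxy)methyl]-2,6-dimethylcyclohex-1-en-1-yl}-3,7-dimethylnon-3-en-1-ol F4 as both carbinol epimers. Dess–Martin oxidation gives (3E,7S)-9-[(tert-butyldiphenylsilyl)oxy]-1-{(6R)-6-[(methoxymethoxy)methyl]-2,6-dimethylcyclohex-1-en-1-yl}-3,7-dimethylnon-3-en-1-one F5, and Corey–Bakshi–Shibata reduction gives (1S,3E,7S)-9-[(tert-butyldiphenylsilyl)oxy]-1-{(6R)-6-[(methoxymethoxy)methyl]-2,6-dimethylcyclohex-1-en-1-yl}-3,7-dimethylnon-3-en-1-ol F6. KH/18-crown-6 then effects the anionic oxy-Cope rearrangement to aldehyde 19, which is cyclised with Me2AlCl to 20 as in step 11.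

2. Step 12. Thiocarbonylation of the axial hydroxyl, which is flanked by the two syn-axial methyl groups, may stall; in step 13, rearrangement of the homoallylic radical could also compete. Fallback (sets out from 20, comes back at 22): the alcohol is oxidised (Dess–Martin periodinane, NaHCO3) to (13S)-15-[(tert-butyldiphenylsilyl)oxy]-18-(methoxymethoxy)labd-8(17)-en-6-one F7. This is condensed with p-toluenesulfonohydrazide to N'-[(13S)-15-[(tert-butyldiphenylsilyl)oxy]-18-(methoxymethoxy)labd-8(17)-en-6-ylidene]-4-methylbenzenesulfonohydrazide F8, and reduced with catecholborane then NaOAc to 22. The β,γ-unsaturated ketone has to be kept under buffered conditions so that the alkene does not move into conjugation.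

3. Step 3. Facial selectivity of the conjugate addition may be insufficient with the coordinating CH2OMOM substituent, and incomplete O-silylation of the aluminium enolate would lose the enolate regiochemistry. Fallback (sets out from 4, comes back at 6): the C-4 methyl is introduced through a cyclopropane. Corey–Bakshi–Shibata reduction of 4 gives (1R)-3-[(methoxymethoxy)methyl]cyclohex-2-en-1-ol F9. Hydroxyl-directed Simmons–Smith cyclopropanation (Et2Zn, CH2I2) gives (2R)-6-[(methoxymethoxy)methyl]bicyclo[4.1.0]heptan-2-ol with the cyclopropane cis to the hydroxyl F10. Dess–Martin oxidation gives 6-[(methoxymethoxy)methyl]bicyclo[4.1.0]heptan-2-one F11. Li/NH3 cleaves the external cyclopropane bond, turning the ring CH2 into the C-4 methyl, and the regiodefined enolate is silylated (TMSCl, Et3N) to 6.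

**Further compounds**

F1 | step 11 | (6R)-6-[(methoxymethoxy)methyl]-2,6-dimethylcyclohex-1-ene-1-carbaldehyde | O=CC1=C(C)CCC[C@@]1(C)COCOC
F2 | step 11 | (2E,6S)-8-[(tert-butyldiphenylsilyl)oxy]-2,6-dimethyloct-2-en-1-ol | C[C@H](CCO[Si](c1ccccc1)(c1ccccc1)C(C)(C)C)CC/C=C(\C)CO
F3 | step 11 | tert-butyl{[(3S,6E)-8-chloro-3,7-dimethyloct-6-en-1-yl]oxy}diphenylsilane | C[C@H](CCO[Si](c1ccccc1)(c1ccccc1)C(C)(C)C)CC/C=C(\C)CCl
F4 | step 11 | (3E,7S)-9-[(tert-butyldiphenylsilyl)oxy]-1-{(6R)-6-[(methoxymethoxy)methyl]-2,6-dimethylcyclohex-1-en-1-yl}-3,7-dimethylnon-3-en-1-ol (C-1 epimers) | OC(C/C(C)=C/CC[C@H](C)CCO[Si](c2ccccc2)(c3ccccc3)C(C)(C)C)C1=C(C)CCC[C@@]1(C)COCOC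
F5 | step 11 | (3E,7S)-9-[(tert-butyldiphenylsilyl)oxy]-1-{(6R)-6-[(methoxymethoxy)methyl]-2,6-dimethylcyclohex-1-en-1-yl}-3,7-dimethylnon-3-en-1-one | O=C(C/C(C)=C/CC[C@H](C)CCO[Si](c2ccccc2)(c3ccccc3)C(C)(C)C)C1=C(C)CCC[C@@]1(C)COCOC
F6 | step 11 | (1S,3E,7S)-9-[(tert-butyldiphenylsilyl)oxy]-1-{(6R)-6-[(methoxymethoxy)methyl]-2,6-dimethylcyclohex-1-en-1-yl}-3,7-dimethylnon-3-en-1-ol | O[C@@H](C/C(C)=C/CC[C@H](C)CCO[Si](c2ccccc2)(c3ccccc3)C(C)(C)C)C1=C(C)CCC[C@@]1(C)COCOC
F7 | step 12 | (13S)-15-[(tert-butyldiphenylsilyl)oxy]-18-(methoxymethoxy)labd-8(17)-en-6-one | C=C1CC(=O)[C@H]2[C@](C)(COCOC)CCC[C@]2(C)[C@H]1CC[C@H](C)CCO[Si](c3ccccc3)(c4ccccc4)C(C)(C)C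
F8 | step 12 | N'-[(13S)-15-[(tert-butyldiphenylsilyl)oxy]-18-(methoxymethoxy)labd-8(17)-en-6-ylidene]-4-methylbenzenesulfonohydrazide | C=C1CC(=NNS(=O)(=O)c5ccc(C)cc5)[C@H]2[C@](C)(COCOC)CCC[C@]2(C)[C@H]1CC[C@H](C)CCO[Si](c3ccccc3)(c4ccccc4)C(C)(C)C
F9 | step 3 | (1R)-3-[(methoxymethoxy)methyl]cyclohex-2-en-1-ol | O[C@H]1C=C(COCOC)CCC1
F10 | step 3 | (2R)-6-[(methoxymethoxy)methyl]bicyclo[4.1.0]heptan-2-ol, cyclopropane cis to OH | O[C@@H]1CCC[C@]2(COCOC)C[C@H]12
F11 | step 3 | 6-[(methoxymethoxy)methyl]bicyclo[4.1.0]heptan-2-one (configuration as in F10) | O=C1CCC[C@]2(COCOC)C[C@H]12
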